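The closed, stirred vessel holds starting material, partner, second substrate and free catalyst at one temperature, and the target grows as a fraction of the starting material charged.

| setting | Friday's | Saturday's | Wednesday's | north-west | south-west | south | east |
|---|---|---|---|---|---|---|---|
| starting material | 0.012 M | 0.012 M | 0.012 M | 0.012 M | 0.012 M | 0.012 M | 0.012 M |
| partner | 4.2 equiv | 6.6 equiv | 3 equiv | 3.00 equiv | 3.00 equiv | 3.00 equiv | 3.00 equiv |
| second substrate | 1 equiv | 1 equiv | 1 equiv | 1.00 equiv | 1.00 equiv | 1.00 equiv | 1.00 equiv |
| free catalyst | 0.55 mol% | 0.55 mol% | 0.83 mol% | 0.55 mol% | 0.55 mol% | 0.55 mol% | 0.55 mol% |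
| temperature | −40 °C | 10 °C | −40 °C | −35 °C | 25 °C | −5 °C | 55 °C |
| remark | run made earlier | run made earlier | run made earlier |  |  |  |  |
| time |  |  |  | 25 h | 25 h | 25 h | 25 h |

| run | time / h | target / % | starting material / % |
|---|---|---|---|
| Friday's | 2.50 | 1.0 | 99.6 |
| Friday's | 4.00 | 0.7 | 99.2 |
| Friday's | 6.00 | 0.9 | 98.3 |
| Friday's | 10.0 | 2.4 | 97.3 |
| Friday's | 20.0 | 4.7 | 95.3 |
| Friday's | 30.0 | 6.2 | 93.0 |
| Saturday's | 0.500 | 5.2 | 94.7 |
| Saturday's | 1.00 | 9.8 | 90.5 |
| Saturday's | 1.50 | 14.3 | 85.9 |
| Saturday's | 2.00 | 17.7 | 81.9 |
| Saturday's | 2.50 | 21.7 | 78.5 |
| Saturday's | 3.00 | 24.7 | 74.9 |
| Wednesday's | 2.50 | 0.5 | 98.9 |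
| Wednesday's | 5.00 | 1.9 | 98.3 |
| Wednesday's | 8.00 | 2.1 | 97.6 |
| Wednesday's | 15.0 | 3.4 | 96.4 |
| Wednesday's | 30.0 | 7.8 | 92.4 |

(readings scatter by 0.3 percentage points)

- the best flask by amount of target, in percent of the starting material charged; "all alike" if 1.5 percentage points covers them all (north-west / south-west / south / east / all alike)
- amount of target at the end, in percent of the starting material charged, north-west
- amount of target at the end, in percent of the starting material charged, south-west
- amount of target at the end, in percent of the starting material charged, south
- amount of target at the end, in percent of the starting material charged, east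



Saturday's run bends. From the start to 1.50 h the starting material falls with a first-order constant of 0.101 h⁻¹, and from then to 3.00 h with 0.0914 h⁻¹, which is slower. Taking the making constant as proportional to partner, which Friday's and Wednesday's runs allow, this drift reads as partner fading with a loss constant of 0.0691 h⁻¹, a life of 14.5 h. With a scatter of 0.3 percentage points on each point, this is a rough reading.

Two extreme flasks can be solved in the head. If partner stands at its charge (the pseudo-first-order case), the fraction of starting material left is exp(−kt), with k the making constant, and the target climbs toward the whole charge. If partner fades long before the end, its mean over the run shrinks as the time grows, so kt stops at k/d and the fraction left stops at exp(−k/d). A real flask, with partner fading all the while, has a mean partner over the run that lies under the charge and also under the charge divided by dt, the mean that the second extreme counts, so its target stands under both.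

Scaled to 3.00 equiv of partner, k/d is 0.667. This ratio of making constant to partner's loss constant, the reach, gives a ceiling on the target of 48.7%. The life read above is shorter than the 25 h allowed, so the second extreme applies to the warm flasks. This reckoning assumes, without proof from the readings, that the loss warms at least as steeply as the making. South-west and east then stand under that ceiling, and the best flask lies at a middle temperature.

The forecast differs. It names east and gives 6.2% for north-west, 73% for south-west, 34% for south and 88% for east, reading the bend as "second order, with starting material and the 1-equiv second substrate consumed together". Its east value is what first order to completion through the last reading of Saturday's run gives.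

The flasks give 6.09% in north-west, 17.0% in south-west, 34.1% in south and 2.89% in east, so the best is south.

    starting material + partner + free catalyst → free catalyst + target (k = 46000 M⁻² h⁻¹, Ea = 37.0 kJ mol⁻¹)
    second substrate + partner + free catalyst → free catalyst + second product (k = 16000 M⁻² h⁻¹, Ea = 45.0 kJ mol⁻¹)
    free catalyst → spent catalyst (k = 5.30 × 10⁻⁵ h⁻¹, Ea = 110 kJ mol⁻¹)
    partner → decomposed reagent (k = 0.540 h⁻¹, Ea = 89.0 kJ mol⁻¹)
    (constants at 25 °C)

East's target, read through the same rule, means a reach of 0.0293, far under the 0.667 reckoned. The main reason is partner's decomposition: without that step the same flask gives 99.3% instead of 2.89%. At the start of east, partner goes into decomposed reagent 100 times as fast as into target, and 0% of it stands at the end. Charged at 0.030 M, with equivalents and loadings held, the neighbour of east multiplies partner and catalyst together, so its reach is 0.183, which means 16.7%; that flask holds 15.7%.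

The numbers in the tables were generated by integration on assumed constants; scatter was added.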